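A direct plan would join two finished flavones at the ether oxygen. Apigenin would be perbenzylated and iodinated at C8 to give A1, genkwanin (A2) would be made by mono-methylation of apigenin, and a copper-mediated Ullmann etherification of A1 with the 4'-hydroxyl of A2 would give the protected biflavone ether A3, to be debenzylated. Its weakest steps would be:
- the aryl C–O coupling: C8 lies between two ortho oxygen substituents and the flavone phenol is electron-poor and poorly soluble, so reduction of the iodide would compete;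
- the C8-selective iodination of ring A, where C6 competes;
- the mono-methylation at O7, where O4' and double alkylation compete.

The route never makes an aryl C–O bond at C8. The ether oxygen is fixed to an sp3 carbon by Williamson alkylation, and ring A of the apigenin half is then built around it. A 4-pyranone-3-carboxylate that already holds O1, C2, C3, C4, C4a, C8a and the ArO–CH2 group (future C8) is acetylated on that CH2 and closed by Claisen condensation onto its own ester (future C5). One operation thus forms C8–C7 and C6–C5 and the 5,7-dihydroxy pattern, with the aryloxy group necessarily beside O1. Coupling at a hindered carbon, the C6/C8 question and the selective methylation of apigenin all disappear; the methoxy group arrives in a commercial acetophenone.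

Key step: step 5

Remark: the target has no stereocentre; 1,3-dicarbonyl compounds are written as keto tautomers, and the sp3 centre of 12 is racemic and is lost on aromatisation.

Step 1
Reactants: 1 4-iodophenol
Product: 2 1-iodo-4-(methoxymethoxy)benzene
Conditions: MOMCl (1.3 equiv), i-Pr2NEt (1.5 equiv), CH2Cl2, 0 °C → rt
Reagents that add atoms: chloromethyl methyl ether, COCCl
Why: Alkylation of the phenoxide with the α-chloro ether (Williamson-type acetal formation) should give a MOM ether that survives the amide bases and the acid chloride chemistry ahead and leaves in the last step; no stereocentre is formed.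

Step 2
Reactants: 2 1-iodo-4-(methoxymethoxy)benzene; 3 propiolic acid
Product: 4 3-[4-(methoxymethoxy)phenyl]prop-2-ynoic acid
Conditions: Pd(PPh3)2Cl2 (5 mol%), 1,4-bis(diphenylphosphino)butane (10 mol%), DBU (2.2 equiv), DMSO, rt, 12 h; cold aq. citric acid
Reagents that add atoms: none
Why: Copper-free Sonogashira-type coupling of the aryl iodide with propiolic acid, held as its DBU carboxylate, should give the arylpropiolic acid directly; at room temperature decarboxylation of the product should not set in and the acetal is inert.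

Step 3
Reactants: 5 methyl 4-hydroxybenzoate; 6 methyl 4-chloro-3-oxobutanoate
Product: 7 methyl 4-[4-(methoxycarbonyl)phenoxy]-3-oxobutanoate
Conditions: NaH (2.1 equiv), THF–DMF, 0 °C; then 6, 0 → 45 °C
Reagents that add atoms: none
Why: Williamson ether synthesis in which the second equivalent of NaH stores 6 as its enolate, so that the phenoxide should displace the primary chloride by SN2 without self-condensation; the future C8–O bond is thereby made on an unhindered sp3 carbon.

Step 4
Reactants: 4 3-[4-(methoxymethoxy)phenyl]prop-2-ynoic acid; 7 methyl 4-[4-(methoxycarbonyl)phenoxy]-3-oxobutanoate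
Product: 10 methyl 2-{[4-(methoxycarbonyl)phenoxy]methyl}-6-[4-(methoxymethoxy)phenyl]-4-oxo-4H-pyran-3-carboxylate, via arylpropioloyl chloride 8 (not isolated), via tricarbonyl ynone 9 (not isolated)
Conditions: 4, 1-chloro-N,N,2-trimethylprop-1-en-1-amine (1.1 equiv), CH2Cl2, 0 °C, 1 h; add to 7, MgCl2 (1.2 equiv), pyridine (2.5 equiv), CH2Cl2, 0 °C → rt; work-up; then K2CO3 (0.3 equiv), MeCN, 50 °C
Reagents that add atoms: none
Why: C-acylation of the chelated magnesium enolate of the β-keto ester by the alkynoyl chloride (made without HCl by the chloroenamine, so the acetal survives) and base-catalysed 6-endo-dig oxa-Michael addition of the ketone enol oxygen to the ynone, the classical 4-pyranone synthesis from β-dicarbonyl compounds and arylpropioloyl chlorides, should fix O1, C2, C3 and C4 of the apigenin half; conjugate addition puts oxygen on the aryl-bearing alkyne carbon rather than closing a furanone.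

Step 5
Reactants: 10 methyl 2-{[4-(methoxycarbonyl)phenoxy]methyl}-6-[4-(methoxymethoxy)phenyl]-4-oxo-4H-pyran-3-carboxylate; 11 1-acetyl-1H-benzotriazole
Product: 13 methyl 4-({5,7-dihydroxy-2-[4-(methoxymethoxy)phenyl]-4-oxo-4H-chromen-8-yl}oxy)benzoate, via C-acetylated pyranone 12 (not isolated)
Conditions: LiHMDS (2.2 equiv), THF, −78 °C; 11 (1.1 equiv), −78 → −20 °C; then LDA (4 equiv), −78 → 0 °C, 2 h; 1 M HCl, 0 °C
Reagents that add atoms: none
Why: Proposed new method: the CH2 between the ether oxygen and C2 of the pyranone is the only acidic site of 10 (vinylogous to the C4 ketone and to the C3 ester), so LiHMDS should give one extended dienolate, which the N-acylbenzotriazole acetylates on that carbon because C3 is fully substituted; the second equivalent of LiHMDS stores the product as its stabilised anion 12, and LDA (in excess over the hexamethyldisilazane already present) then removes a methyl proton to give a 1,3-dicarbonyl-type dianion whose terminal carbanion attacks the neighbouring C3 methyl ester. This Claisen closure is 6-exo-trig (bond C6–C5), methoxide leaves, and double enolisation of the cyclic triketone aromatises it irreversibly to the 5,7-dihydroxy ring A, which also erases the racemic centre of 12, so no stereocentre remains. The closest known reaction types are the lateral metalation and acylation of 2-alkyl-4-pyranones and the Claisen cyclisation of β-diketone dianions or 2-(2-oxopropyl)benzoates to acylphloroglucinols and naphthalene-1,3-diols in polyketide-model chemistry; building ring A of a flavone on a 4-pyranone-3-carboxylate that carries an α-aryloxy group has not been shown. The step needs site selectivity between two esters and the 8- versus 6-aryloxy regiochemistry: the first is secured because only the pyranone ester is within reach of a six-membered transition state (the benzoate sits para across the ether), the second by construction, since the carbon that carries the aryloxy group is bonded to the pyranone carbon that already holds O1. A closure onto the C4 ketone would demand a bridgehead double bond and is excluded.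

Step 6
Reactants: 13 methyl 4-({5,7-dihydroxy-2-[4-(methoxymethoxy)phenyl]-4-oxo-4H-chromen-8-yl}oxy)benzoate
Product: 14 methyl 4-({5,7-bis(methoxymethoxy)-2-[4-(methoxymethoxy)phenyl]-4-oxo-4H-chromen-8-yl}oxy)benzoate
Conditions: NaH (2.5 equiv), MOMCl (3 equiv), DMF, 0 °C → rt
Reagents that add atoms: chloromethyl methyl ether, COCCl
Why: Double Williamson-type O-alkylation; NaH in DMF is chosen because the hydrogen-bonded 5-OH resists amine bases, and masking both phenols should keep the ester partner neutral and soluble for the Claisen condensation while all three acetals leave together at the end.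

Step 7
Reactants: 14 methyl 4-({5,7-bis(methoxymethoxy)-2-[4-(methoxymethoxy)phenyl]-4-oxo-4H-chromen-8-yl}oxy)benzoate; 15 1-(2,6-dihydroxy-4-methoxyphenyl)ethan-1-one
Product: 16 1-(2,6-dihydroxy-4-methoxyphenyl)-3-[4-({5,7-bis(methoxymethoxy)-2-[4-(methoxymethoxy)phenyl]-4-oxo-4H-chromen-8-yl}oxy)phenyl]propane-1,3-dione
Conditions: 15 (1.5 equiv), LiHMDS (5 equiv), THF, −78 → −10 °C, 1 h; 14, −10 °C → rt, 12 h; 1 M HCl, 0 °C
Reagents that add atoms: none
Why: Crossed Claisen condensation in which the carbon enolate of the doubly O-lithiated acetophenone, used without protection as in polyanion syntheses of polyhydroxyflavones, should attack the non-enolisable aryl ester, and formation of the β-diketonate drives the equilibrium; the 7-methoxy group of the genkwanin half comes in ready-made.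

Step 8
Reactants: 16 1-(2,6-dihydroxy-4-methoxyphenyl)-3-[4-({5,7-bis(methoxymethoxy)-2-[4-(methoxymethoxy)phenyl]-4-oxo-4H-chromen-8-yl}oxy)phenyl]propane-1,3-dione
Product: 17 5-hydroxy-2-[4-({5,7-dihydroxy-2-(4-hydroxyphenyl)-4-oxo-4H-chromen-8-yl}oxy)phenyl]-7-methoxy-4H-chromen-4-one (CNP0424791.0)
Conditions: conc. HCl (10 equiv), MeOH–THF 2:1, 60 °C, 6 h
Reagents that add atoms: none
Why: Acid-catalysed cyclodehydration of the 2-hydroxyaryl 1,3-diketone should close ring C of the genkwanin half (the two ortho hydroxyls are equivalent, so only the 5-hydroxy-7-methoxyflavone can form) while the three acetals are transferred to methanol; the conditions are far milder than those of a Wessely–Moser isomerisation, so the aryloxy group should stay at C8, and no stereocentre is formed.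

Compound list
1 | 4-iodophenol | Oc1ccc(I)cc1 | starting material
2 | 1-iodo-4-(methoxymethoxy)benzene | COCOc1ccc(I)cc1 | intermediate
3 | propiolic acid (prop-2-ynoic acid) | C#CC(=O)O | starting material
4 | 3-[4-(methoxymethoxy)phenyl]prop-2-ynoic acid | COCOc1ccc(C#CC(=O)O)cc1 | intermediate
5 | methyl 4-hydroxybenzoate | COC(=O)c1ccc(O)cc1 | starting material
6 | methyl 4-chloro-3-oxobutanoate | COC(=O)CC(=O)CCl | starting material
7 | methyl 4-[4-(methoxycarbonyl)phenoxy]-3-oxobutanoate | COC(=O)CC(=O)COc1ccc(C(=O)OC)cc1 | intermediate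
8 | 3-[4-(methoxymethoxy)phenyl]prop-2-ynoyl chloride | COCOc1ccc(C#CC(Cl)=O)cc1 | intermediate
9 | methyl 2-{[4-(methoxycarbonyl)phenoxy]acetyl}-5-[4-(methoxymethoxy)phenyl]-3-oxopent-4-ynoate | COC(=O)c1ccc(OCC(=O)C(C(=O)OC)C(=O)C#Cc2ccc(OCOC)cc2)cc1 | intermediate
10 | methyl 2-{[4-(methoxycarbonyl)phenoxy]methyl}-6-[4-(methoxymethoxy)phenyl]-4-oxo-4H-pyran-3-carboxylate | COC(=O)c1ccc(OCc2oc(-c3ccc(OCOC)cc3)cc(=O)c2C(=O)OC)cc1 | intermediate
11 | 1-acetyl-1H-benzotriazole, 1-(1H-benzotriazol-1-yl)ethan-1-one | CC(=O)n1nnc2ccccc21 | starting material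
12 | methyl 2-{1-[4-(methoxycarbonyl)phenoxy]-2-oxopropyl}-6-[4-(methoxymethoxy)phenyl]-4-oxo-4H-pyran-3-carboxylate (racemic) | COC(=O)c1ccc(OC(C(C)=O)c2oc(-c3ccc(OCOC)cc3)cc(=O)c2C(=O)OC)cc1 | intermediate
13 | methyl 4-({5,7-dihydroxy-2-[4-(methoxymethoxy)phenyl]-4-oxo-4H-chromen-8-yl}oxy)benzoate | COC(=O)c1ccc(Oc2c(O)cc(O)c3c(=O)cc(-c4ccc(OCOC)cc4)oc23)cc1 | intermediate
14 | methyl 4-({5,7-bis(methoxymethoxy)-2-[4-(methoxymethoxy)phenyl]-4-oxo-4H-chromen-8-yl}oxy)benzoate | COC(=O)c1ccc(Oc2c(OCOC)cc(OCOC)c3c(=O)cc(-c4ccc(OCOC)cc4)oc23)cc1 | intermediate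
15 | 1-(2,6-dihydroxy-4-methoxyphenyl)ethan-1-one | COc1cc(O)c(C(C)=O)c(O)c1 | starting material
16 | 1-(2,6-dihydroxy-4-methoxyphenyl)-3-[4-({5,7-bis(methoxymethoxy)-2-[4-(methoxymethoxy)phenyl]-4-oxo-4H-chromen-8-yl}oxy)phenyl]propane-1,3-dione | COc1cc(O)c(C(=O)CC(=O)c2ccc(Oc3c(OCOC)cc(OCOC)c4c(=O)cc(-c5ccc(OCOC)cc5)oc34)cc2)c(O)c1 | intermediate
17 | 5-hydroxy-2-[4-({5,7-dihydroxy-2-(4-hydroxyphenyl)-4-oxo-4H-chromen-8-yl}oxy)phenyl]-7-methoxy-4H-chromen-4-one (CNP0424791.0) | COc1cc(O)c2c(=O)cc(-c3ccc(Oc4c(O)cc(O)c5c(=O)cc(-c6ccc(O)cc6)oc45)cc3)oc2c1 | target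

Total step count: 8. Longest linear sequence: 7 steps (steps 1, 2, 4, 5, 6, 7, 8); step 3 is the side branch.

Steps most likely to fail

Step 5. The lateral dienolate may be acetylated on oxygen or quenched by proton transfer, and the pyranone may be opened by amide base or by the methoxide set free before the Claisen closure is complete. The fallback uses a classical copper-mediated diaryl ether synthesis that sets out from 5 and comes back at 14. Commercial apigenin would be converted (MOMCl, NaH, DMF) into 5,7-bis(methoxymethoxy)-2-[4-(methoxymethoxy)phenyl]-4H-chromen-4-one F1. This would be iodinated at C8 (N-iodosuccinimide, DMF; 5-O-alkylated flavones are halogenated at C8) to 8-iodo-5,7-bis(methoxymethoxy)-2-[4-(methoxymethoxy)phenyl]-4H-chromen-4-one F2. Ullmann etherification of F2 with an excess of the small phenol 5 (CuI, N,N-dimethylglycine, Cs2CO3, dioxane, 100 °C) would give 14, and the route would continue at step 7.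

Step 4. O-acylation of the magnesium enolate, conjugate addition of pyridine to the alkynoyl chloride with oligomerisation, or anti-Michael 5-exo closure to a furanone may prevail. The fallback makes the pyranone at the alkene oxidation level and dehydrogenates it; it sets out from 2 and 7 and comes back at 10. Heck reaction of 2 with acrylic acid (Pd(OAc)2, Et3N, DMF, 80 °C) would give (2E)-3-[4-(methoxymethoxy)phenyl]prop-2-enoic acid F3. The same chloroenamine would convert it into (2E)-3-[4-(methoxymethoxy)phenyl]prop-2-enoyl chloride F4. C-acylation of 7 (MgCl2, pyridine) would give methyl (4E)-2-{[4-(methoxycarbonyl)phenoxy]acetyl}-5-[4-(methoxymethoxy)phenyl]-3-oxopent-4-enoate F5. Oxa-Michael closure (K2CO3, MeCN) would give racemic methyl 6-{[4-(methoxycarbonyl)phenoxy]methyl}-2-[4-(methoxymethoxy)phenyl]-4-oxo-3,4-dihydro-2H-pyran-5-carboxylate F6. Dehydrogenation of F6 with DDQ (dioxane, 90 °C) would give 10.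

Step 7. Acylation of the trianion at the electron-rich aryl ester may be slow, so that proton transfer and decomposition of the polyanion win. The fallback forms the diketone by intramolecular acyl transfer; it sets out from 14 and comes back at 16. Saponification of 14 (LiOH, THF–H2O, rt) would give 4-({5,7-bis(methoxymethoxy)-2-[4-(methoxymethoxy)phenyl]-4-oxo-4H-chromen-8-yl}oxy)benzoic acid F7. Esterification with one hydroxyl of 15 (EDC·HCl, DMAP, CH2Cl2) would give 2-acetyl-3-hydroxy-5-methoxyphenyl 4-({5,7-bis(methoxymethoxy)-2-[4-(methoxymethoxy)phenyl]-4-oxo-4H-chromen-8-yl}oxy)benzoate F8. Baker–Venkataraman rearrangement of F8 (KOH, pyridine, 50 °C) would give 16.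

Further compounds
F1 | step 5 | 5,7-bis(methoxymethoxy)-2-[4-(methoxymethoxy)phenyl]-4H-chromen-4-one | COCOc1ccc(-c2cc(=O)c3c(OCOC)cc(OCOC)cc3o2)cc1
F2 | step 5 | 8-iodo-5,7-bis(methoxymethoxy)-2-[4-(methoxymethoxy)phenyl]-4H-chromen-4-one | COCOc1ccc(-c2cc(=O)c3c(OCOC)cc(OCOC)c(I)c3o2)cc1
F3 | step 4 | (2E)-3-[4-(methoxymethoxy)phenyl]prop-2-enoic acid | COCOc1ccc(/C=C/C(=O)O)cc1
F4 | step 4 | (2E)-3-[4-(methoxymethoxy)phenyl]prop-2-enoyl chloride | COCOc1ccc(/C=C/C(Cl)=O)cc1
F5 | step 4 | methyl (4E)-2-{[4-(methoxycarbonyl)phenoxy]acetyl}-5-[4-(methoxymethoxy)phenyl]-3-oxopent-4-enoate | COC(=O)c1ccc(OCC(=O)C(C(=O)OC)C(=O)/C=C/c2ccc(OCOC)cc2)cc1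
F6 | step 4 | methyl 6-{[4-(methoxycarbonyl)phenoxy]methyl}-2-[4-(methoxymethoxy)phenyl]-4-oxo-3,4-dihydro-2H-pyran-5-carboxylate (racemic) | COC(=O)c1ccc(OCC2=C(C(=O)OC)C(=O)CC(c3ccc(OCOC)cc3)O2)cc1
F7 | step 7 | 4-({5,7-bis(methoxymethoxy)-2-[4-(methoxymethoxy)phenyl]-4-oxo-4H-chromen-8-yl}oxy)benzoic acid | OC(=O)c1ccc(Oc2c(OCOC)cc(OCOC)c3c(=O)cc(-c4ccc(OCOC)cc4)oc23)cc1
F8 | step 7 | 2-acetyl-3-hydroxy-5-methoxyphenyl 4-({5,7-bis(methoxymethoxy)-2-[4-(methoxymethoxy)phenyl]-4-oxo-4H-chromen-8-yl}oxy)benzoate | COc1cc(O)c(C(C)=O)c(OC(=O)c2ccc(Oc3c(OCOC)cc(OCOC)c4c(=O)cc(-c5ccc(OCOC)cc5)oc34)cc2)c1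
A1 | direct plan | 5,7-bis(benzyloxy)-2-[4-(benzyloxy)phenyl]-8-iodo-4H-chromen-4-one | O=c1cc(-c2ccc(OCc3ccccc3)cc2)oc2c(I)c(OCc3ccccc3)cc(OCc3ccccc3)c12
A2 | direct plan | genkwanin, 5-hydroxy-2-(4-hydroxyphenyl)-7-methoxy-4H-chromen-4-one | COc1cc(O)c2c(=O)cc(-c3ccc(O)cc3)oc2c1
A3 | direct plan | 2-[4-({5,7-bis(benzyloxy)-2-[4-(benzyloxy)phenyl]-4-oxo-4H-chromen-8-yl}oxy)phenyl]-5-hydroxy-7-methoxy-4H-chromen-4-one | COc1cc(O)c2c(=O)cc(-c3ccc(Oc4c(OCc5ccccc5)cc(OCc5ccccc5)c5c(=O)cc(-c6ccc(OCc7ccccc7)cc6)oc45)cc3)oc2c1
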